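the same everywhere: starting material 0.068 M; reagent 0.0748 M; free catalyst 0.14 mM
- eta: second substrate 0.068 M; temperature 0 °C; the very flask that is asked about, followed so far
- delta: second substrate 0.068 M; temperature −5 °C; run made earlier
- flask: second substrate 0.0680 M; temperature 0 °C; time 8.0 d

- eta (time / d: target / %): 0.625: 52; 1.67: 64; 3.00: 61; 8.00: 60
- delta (time / d: target / %): 0.625: 44; 1.67: 60; 3.00: 63; 8.00: 66

(readings scatter by 1.5 percentage points)

- Monday's: change nothing and wait 2.5 d more
- Tuesday's: at 8.0 d add reagent, 50.0% of the amount charged, then wait 2.5 d
- Friday's: at 8.0 d take out 90% of the target then present, then wait 2.5 d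
- Thursday's: at 8.0 d add free catalyst, 100% of the amount charged, then wait 2.5 d
- Saturday's: at 8.0 d raise the temperature by 15 K, then wait 2.5 d

- target that was removed still counts
- additions bring no volume worth counting

1. target, in percent of the starting material first charged, at 8.0 d
2. which option adds most target ("none" when 2 percentage points or less is all one gets) (Monday's / Tuesday's / Friday's / Thursday's / Saturday's / none)
3. target present, with what was taken out counted in, in percent of the starting material first charged, after Friday's
4. target present, with what was taken out counted in, in percent of the starting material first charged, after Thursday's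

**Late plateau.** Begin at late times, where the eta flask has stopped climbing. You have 64%, 61% and 60% from 1.67 d onward, each with a scatter of 1.5 percentage points, so you may average them to a plateau of 61.7%. That is my estimate for the target at 8.0 d. The next question is what stopped it.

**Reagent budget.** Now go to the other end, the charge of the eta flask. Its [reagent] of 0.0748 M is less than [starting material] + [second substrate], 0.136 M, so, if each substrate takes one reagent, it cannot serve both substrates in full. I therefore suppose that reagent is the limiting reagent and that its amount at the plateau is near 0. The readings do not show this, so it stays a supposition. Target standing at the plateau per reagent charged is then 56.1%; call this the reagent yield. The last reading of the colder delta flask gives 60.0%, so this share appears to shift with temperature.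

**The options.** If reagent is the budget, waiting, removing target, adding free catalyst and heating give it nothing new to spend, so I expect gains near 0 and 61.7% after Friday's and Thursday's. Tuesday's adds 50.0% of the reagent charge. At an unchanged reagent yield, that gives 31 points.

**Weak link.** That constant yield is the weak link. At the plateau, 38.3% of the starting material charged is not found as target, and I take that share as what late reagent still meets, less than the whole charge that the first reagent met. If the yield shrinks in step with that share, the gain becomes 12 points. I commit to Tuesday's with that gain.

**The forecast.** The forecast reads the stall differently: “I favour catalyst death”. It gives 60.5% (from 59% to 62.5%) and names Thursday's, with 61% after Friday's and 75% after Thursday's. My reckoning differs from it on the best option and on Thursday's.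

**The flask.** The flask gives 61.7% at 8.0 d, and the best option is Tuesday's, which adds 7 points, less than my 12 points. Monday's, Friday's, Thursday's and Saturday's each add 0 points, with 61.7% after Friday's and 61.7% after Thursday's.

    starting material + free catalyst ⇌ catalyst intermediate A (K = 2200 L mol⁻¹, k = 1.47 L mol⁻¹ s⁻¹, Ea = 35.0 kJ mol⁻¹, ΔH = −45.0 kJ mol⁻¹)
    reagent + catalyst intermediate A → free catalyst + target (k = 0.742 L mol⁻¹ s⁻¹, Ea = 52.0 kJ mol⁻¹)
    second substrate + free catalyst ⇌ catalyst intermediate B (K = 306 L mol⁻¹, k = 0.740 L mol⁻¹ s⁻¹, Ea = 51.0 kJ mol⁻¹, ΔH = −45.0 kJ mol⁻¹)
    reagent + catalyst intermediate B → free catalyst + second product (k = 0.0722 L mol⁻¹ s⁻¹, Ea = 46.0 kJ mol⁻¹)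
    reagent + target → over-reaction product (k = 1.74 × 10⁻⁴ L mol⁻¹ s⁻¹, Ea = 72.0 kJ mol⁻¹)
    (constants at 0 °C)

**Shifting uptake.** In this flask, free reagent stands at 0% at 8.00 d, and the reagent yield on the flask's own value is 56.1%. At the start, the forward rate at which starting material takes up free catalyst is 2.0 times the forward rate at which second substrate does, and at the asked time that ratio has fallen to 0.68.

The numbers in the tables were computed from invented constants; noise was put on by code.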